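The earlier runs and the new flask stem from a simulated flask with made-up constants; noise was put on by code.

The question was how the rate of making target in the flask answers to more free catalyst and to more coupling partner, at 10 % conversion.

| setting | Friday's | Thursday's | Tuesday's | flask |
|---|---|---|---|---|
| starting material | 0.035 M | 0.035 M | 0.018 M | 0.035 M |
| coupling partner | 0.016 M | 0.063 M | 0.0315 M | 0.0315 M |
| free catalyst | 0.18 mM | 0.18 mM | 0.18 mM | 0.18 mM |
| remark | run made earlier | run made earlier | run made earlier |  |

- Friday's (time / h: target / %): 4.00: 15.6; 8.00: 15.6; 10.0: 16.2; 15.0: 15.1; 20.0: 16.5
- Thursday's (time / h: target / %): 4.00: 29.7; 8.00: 34.2; 10.0: 36.6; 15.0: 37.7; 20.0: 37.2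
- Tuesday's (time / h: target / %): 1.33: 18.5; 2.50: 31.2; 5.00: 42.5; 10.0: 45.7; 20.0: 45.1

(each reading ± 1 percentage point)

- apparent order in free catalyst when 10 % of the starting material are converted (percent change of the rate of making target for one percent more free catalyst charged)
- apparent order in coupling partner when 10 % of the starting material are converted (percent change of the rate of making target for one percent more coupling partner charged)

- the numbers in the tables scatter with a standard deviation of 1 percentage point
- no earlier run changes the charge of free catalyst; that part of a forecast is a guess

No run changed the free catalyst, so I had no reading for the order in free catalyst, and first order was my guess. But Friday's and Thursday's runs differ in coupling partner at equal starting material. Friday's run stopped near 5.53 mM of target, less than its 16 mM of coupling partner, and Thursday's stopped near 13.1 mM. So I supposed that the coupling partner also decays by itself, first order. If the rate goes as the partner's concentration to a power, and decay takes the larger part of the partner while starting material is held fixed, final target then goes as the partner charged to that same power. The plateau order n, 0.630, is the logarithm of the ratio of final target over the logarithm of the ratio of partner charges. On its scale 0 means the charge makes no difference to final target and 1 means a fixed share of the partner becomes target. I took this reading as my order in coupling partner.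

The forecast gave 1.6 in free catalyst and 0.1 in coupling partner, the second lower than my reckoning, holding that “the partner protects the catalyst”.

The flask gave 1.3 in free catalyst and 0.59 in coupling partner.

    coupling partner + free catalyst → catalyst intermediate A (k = 2320 /M/h)
    starting material + catalyst intermediate A ⇌ catalyst intermediate B (K = 500 /M, k = 5580 /M/h)
    catalyst intermediate B ⇌ free catalyst + target (K = 0.0160 M, k = 29.8 /h)
    coupling partner → decomposed reagent (k = 0.406 /h)

After 15.0 h the flask's coupling partner, the limiting reagent, stood at 0.0067 % of its charge. Carried from Friday's run to the flask's charge, n gives 8.47 mM of final target, and the flask held 8.82 mM at that time. For Tuesday's run, with the same partner charge and half the starting material, n gives the same 8.47 mM, and that run read 8.17 mM.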